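**Retrosynthetic overview**

1. Target 23 ← 22 ← 21 ← 20: the two acetates are put on last; the C17 oxygen comes from SeO2 oxidation of the C17 methyl on C8 of ring B, with C15 already acetylated.
2. 20 ← 13 + 14 + 15: the chain C12–C15 on C9 carries only the C13 methyl stereocentre (C16) and the C15 oxygen, so it is grown carbon by carbon from boron on C11 (CH2, then CH(CH3) from the (+)-sparteine-lithiated carbamate, then CH2, CH2, then B→O). C13 is set by the reagent alone.
3. 13 ← 9 ← 8: the C11 boronate comes from α-face hydroboration of the exocyclic C9=C11 alkene (sets C9, 9α-H); diene 9 comes from Wittig methylenation of the C9 ketone.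
4. 8 ← 1 + 3: ring B is the carvone ring (C5 stereocentre, C7=C8, C9 carbonyl). C10 is made quaternary by two alkylations. Ring A is then closed between C3 and C4 by a hydrogen-atom-transfer radical cyclisation, and the C2 ester is removed.
5. Ring order: ring B (from carvone), then ring A, then the side chain.

Key step: step 8

Remark: labdane numbering is used throughout; the target is read as the normal-series (5S,9R,10S,13S) diacetate (5α-H, 9α-H, 10β-CH3), and both enantiomers of sparteine are taken as commercial reagents.

**Route**

Step 1
Reactants: 1 (R)-(−)-carvone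
Product: 2 (5R)-6-methylcarvone (both C6 epimers)
Conditions: LiN(i-Pr)2 (LDA), THF, −78 °C; MeI, −78 → 0 °C
Reagents that add atoms: iodomethane, CI
Why: kinetic deprotonation at the α′-carbon gives the cross-conjugated lithium dienolate, which is C-methylated (enolate alkylation); the configuration of the new centre does not matter because it is enolised again in step 2.

Step 2
Reactants: 2 (5R)-6-methylcarvone; 3 methyl 2-(bromomethyl)acrylate
Product: 4 methyl 2-{[(1S,6S)-1,3-dimethyl-2-oxo-6-(prop-1-en-2-yl)cyclohex-3-en-1-yl]methyl}prop-2-enoate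
Conditions: LiN(i-Pr)2 (LDA), THF, −78 → −20 °C; 3, −78 → 0 °C
Reagents that add atoms: none
Why: enolate alkylation with a highly reactive allylic bromide, in which the electrophile should enter anti to the neighbouring isopropenyl group, so that the quaternary centre (future C10) carries CH3 cis and the acrylate arm trans to the isopropenyl group.

Step 3
Reactants: 4 methyl 2-{[(1S,6S)-1,3-dimethyl-2-oxo-6-(prop-1-en-2-yl)cyclohex-3-en-1-yl]methyl}prop-2-enoate
Product: 5 methyl 11-nor-9-oxodrim-7-ene-2-carboxylate (trans-fused, 5α-H, 10β-CH3, C2 epimers)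
Conditions: Fe(acac)3 (0.3 equiv), PhSiH3 (2.5 equiv), EtOH/ethylene glycol 5:1, 60 °C
Reagents that add atoms: none
Why: metal-hydride hydrogen-atom transfer to the electron-rich isopropenyl group gives the tertiary C4 radical, which closes ring A by 6-endo Giese addition to the acrylate terminus (reductive olefin coupling); the trans ring fusion follows from the trans arrangement of the two arms fixed in step 2, and the C2 centre is removed later.

Step 4
Reactants: 5 methyl 11-nor-9-oxodrim-7-ene-2-carboxylate
Product: 6 11-nor-9-oxodrim-7-ene-2-carboxylic acid (C2 epimers)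
Conditions: LiOH·H2O, THF/MeOH/H2O, rt; then 1 M HCl
Reagents that add atoms: lithium hydroxide, [Li+].[OH-]
Why: saponification of an unhindered secondary methyl ester, under which the hindered enone and the quaternary C10 are not affected.

Step 5
Reactants: 6 11-nor-9-oxodrim-7-ene-2-carboxylic acid
Product: 8 the enone 11-nor-drim-7-en-9-one, via Barton ester 7 (not isolated)
Conditions: N-hydroxypyridine-2-thione, DCC, DMAP (cat.), CH2Cl2, 0 °C → rt, dark; then t-BuSH, hν (tungsten lamp), rt
Reagents that add atoms: none
Why: Barton reductive decarboxylation, in which the thiohydroxamate ester fragments under light to the secondary C2 radical that takes hydrogen from the thiol; the enone is not a partner for this radical chain and both C2 epimers converge on one product.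

Step 6
Reactants: 8 11-nor-drim-7-en-9-one
Product: 9 drima-7,9(11)-diene
Conditions: Ph3PCH3Br, KOt-Bu, toluene, 90 °C
Reagents that add atoms: methyltriphenylphosphonium bromide, C[P+](c1ccccc1)(c1ccccc1)c1ccccc1.[Br-]
Why: Wittig methylenation under the hot alkoxide conditions used for hindered ketones, where the small ylide still reaches the C9 carbonyl between C8 and the quaternary C10 and enolisation towards C6 is reversible.

Step 7
Reactants: 9 drima-7,9(11)-diene; 10 pinacol
Product: 13 drim-7-en-11-yl pinacol boronate, via dicyclohexyl(drim-7-en-11-yl)borane 11 (not isolated), via dicyclohexyl drim-7-en-11-ylboronate 12 (not isolated)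
Conditions: Chx2BH (from BH3·SMe2 and cyclohexene), THF, 0 °C → rt; Me3NO (anhydrous, 2.1 equiv), 0 °C → rt; 10, rt
Reagents that add atoms: borane–dimethyl sulfide, [BH3-][S+](C)C
Why: hydroboration with a bulky dialkylborane should take the 1,1-disubstituted C9=C11 alkene in preference to the trisubstituted C7=C8, with boron on C11 and hydrogen delivered to C9 from the α face anti to the axial C10 methyl (sets 9α-H), after which amine-oxide oxidation cleaves the two secondary cyclohexyl–boron bonds in preference to the β-branched primary C11–B bond and pinacol transesterifies the resulting boronate.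

Step 8
Reactants: 13 drim-7-en-11-yl pinacol boronate; 14 bromochloromethane; 15 ethyl N,N-diisopropylcarbamate
Product: 20 (13S)-labd-7-en-15-ol, via C12 pinacol boronate 16 (not isolated), via C13 pinacol boronate 17 (not isolated), via C14 pinacol boronate 18 (not isolated), via C15 pinacol boronate 19 (not isolated)
Conditions: one telescoped operation under argon: (a) 14 (2.0 equiv), n-BuLi (1.8 equiv), Et2O, −78 °C → rt, then volatiles stripped in vacuo and residue taken up in Et2O; (b) solution added to 15 (1.4 equiv) pre-lithiated with s-BuLi/(+)-sparteine (Et2O, −78 °C, 5 h), −78 °C, 1 h, then 35 °C, 16 h; (c) 14, n-BuLi, −78 °C → rt, carried out twice in succession; (d) 2 M NaOH, 30% H2O2, THF, 0 °C → rt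
Reagents that add atoms: hydrogen peroxide, OO
Why: Each carbenoid (LiCH2Cl from Br/Li exchange on 14, or the α-lithiated carbamate from 15) adds to boron to give a tetracoordinate boronate, and on warming the alkyl group shifts from boron to the carbenoid carbon anti to the leaving group (chloride or carbamate), so that C11–C12, C12–C13, C13–C14 and C14–C15 form in turn before stereoretentive B→O oxidation; this is the Matteson homologation interleaved with a sparteine-mediated lithiation–borylation, run iteratively. No ring is closed. The only new stereocentre, C13, is set by the reagent: s-BuLi/(+)-sparteine removes the pro-R hydrogen of 15 to give the configurationally stable (R)-lithiated carbamate, which is borylated with retention and rearranges with inversion to the (S)-secondary boronic ester 17, and C13 then migrates with retention in both CH2 insertions and ends as 13S. The step needs exactly one insertion per cycle, which is secured because boronate formation at −78 °C is complete before any migration starts on warming, by which time the excess thermally labile carbenoid has decomposed. It also needs chemoselectivity for boron, which the substrate provides because the chain has no other electrophilic or acidic site and the C7=C8 alkene and the allylic C9–H do not react with the organolithiums at −78 °C.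

Step 9
Reactants: 20 (13S)-labd-7-en-15-ol
Product: 21 (13S)-labd-7-en-15-yl acetate
Conditions: Ac2O, pyridine, DMAP (cat.), CH2Cl2, rt
Reagents that add atoms: acetic anhydride, CC(=O)OC(C)=O
Why: DMAP-catalysed acylation of an unhindered primary alcohol, which also protects C15 during the oxidation that follows.

Step 10
Reactants: 21 (13S)-labd-7-en-15-yl acetate
Product: 22 15-acetoxy-labd-7-en-17-ol
Conditions: SeO2 (0.5 equiv), t-BuOOH (3 equiv), CH2Cl2, rt
Reagents that add atoms: tert-butyl hydroperoxide, CC(C)(C)OO (terminal source of the C17 oxygen, passed on by selenium dioxide, O=[Se]=O)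
Why: SeO2 allylic oxidation (ene reaction, then [2,3]-sigmatropic shift) attacks at the more substituted alkene carbon C8, where the C17 methyl should react in preference to the hindered C9 methine and the double bond returns to C7=C8, while t-BuOOH recycles selenium and favours the alcohol stage; no stereocentre is involved.

Step 11
Reactants: 22 15-acetoxy-labd-7-en-17-ol
Product: 23 (13S)-labd-7-ene-15,17-diyl diacetate (target)
Conditions: Ac2O, pyridine, DMAP (cat.), CH2Cl2, rt
Reagents that add atoms: acetic anhydride, CC(=O)OC(C)=O
Why: DMAP-catalysed acylation of the primary allylic alcohol under non-acidic conditions, so that no allylic transposition is expected.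

**Compound list**

1 | (R)-(−)-carvone | O=C1C(C)=CC[C@@H](C(C)=C)C1 | starting material
2 | (5R)-6-methylcarvone, (5R)-2,6-dimethyl-5-(prop-1-en-2-yl)cyclohex-2-en-1-one, C6 epimers | O=C1C(C)=CC[C@@H](C(C)=C)C1C | intermediate
3 | methyl 2-(bromomethyl)acrylate | C=C(CBr)C(=O)OC | starting material
4 | methyl 2-{[(1S,6S)-1,3-dimethyl-2-oxo-6-(prop-1-en-2-yl)cyclohex-3-en-1-yl]methyl}prop-2-enoate (acrylate arm trans to isopropenyl, CH3 cis) | O=C1C(C)=CC[C@@H](C(C)=C)[C@]1(C)CC(=C)C(=O)OC | intermediate
5 | methyl 11-nor-9-oxodrim-7-ene-2-carboxylate (5α-H, 10β-CH3, C2 epimers) | O=C1C(C)=CC[C@H]2C(C)(C)CC(C(=O)OC)C[C@]12C | intermediate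
6 | 11-nor-9-oxodrim-7-ene-2-carboxylic acid (C2 epimers) | O=C1C(C)=CC[C@H]2C(C)(C)CC(C(=O)O)C[C@]12C | intermediate
7 | 2-thioxopyridin-1(2H)-yl 11-nor-9-oxodrim-7-ene-2-carboxylate (Barton ester) | O=C1C(C)=CC[C@H]2C(C)(C)CC(C(=O)ON3C=CC=CC3=S)C[C@]12C | intermediate
8 | 11-nor-drim-7-en-9-one, (4aS,8aS)-2,5,5,8a-tetramethyl-4a,5,6,7,8,8a-hexahydronaphthalen-1(4H)-one | O=C1C(C)=CC[C@H]2C(C)(C)CCC[C@]12C | intermediate
9 | drima-7,9(11)-diene | C=C1C(C)=CC[C@H]2C(C)(C)CCC[C@]12C | intermediate
10 | pinacol | CC(C)(O)C(C)(C)O | starting material
11 | dicyclohexyl(drim-7-en-11-yl)borane | C1CCCCC1B(C1CCCCC1)C[C@H]1C(C)=CC[C@H]2C(C)(C)CCC[C@]12C | intermediate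
12 | dicyclohexyl drim-7-en-11-ylboronate | C1CCCCC1OB(OC1CCCCC1)C[C@H]1C(C)=CC[C@H]2C(C)(C)CCC[C@]12C | intermediate
13 | drim-7-en-11-yl pinacol boronate | CC1(C)OB(C[C@H]2C(C)=CC[C@H]3C(C)(C)CCC[C@]23C)OC1(C)C | intermediate
14 | bromochloromethane | ClCBr | starting material
15 | ethyl N,N-diisopropylcarbamate | CCOC(=O)N(C(C)C)C(C)C | starting material
16 | 13,14,15,16-tetranorlabd-7-en-12-yl pinacol boronate (boron on C12) | CC1(C)OB(CC[C@H]2C(C)=CC[C@H]3C(C)(C)CCC[C@]23C)OC1(C)C | intermediate
17 | (13S)-14,15-dinorlabd-7-en-13-yl pinacol boronate (boron on C13) | CC1(C)OB([C@@H](C)CC[C@H]2C(C)=CC[C@H]3C(C)(C)CCC[C@]23C)OC1(C)C | intermediate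
18 | 15-norlabd-7-en-14-yl pinacol boronate (boron on C14, C13 as in the target) | CC1(C)OB(C[C@@H](C)CC[C@H]2C(C)=CC[C@H]3C(C)(C)CCC[C@]23C)OC1(C)C | intermediate
19 | labd-7-en-15-yl pinacol boronate (boron on C15, C13 as in the target) | CC1(C)OB(CC[C@@H](C)CC[C@H]2C(C)=CC[C@H]3C(C)(C)CCC[C@]23C)OC1(C)C | intermediate
20 | (13S)-labd-7-en-15-ol | OCC[C@@H](C)CC[C@H]1C(C)=CC[C@H]2C(C)(C)CCC[C@]12C | intermediate
21 | (13S)-labd-7-en-15-yl acetate | CC(=O)OCC[C@@H](C)CC[C@H]1C(C)=CC[C@H]2C(C)(C)CCC[C@]12C | intermediate
22 | 15-acetoxy-labd-7-en-17-ol | CC(=O)OCC[C@@H](C)CC[C@H]1C(CO)=CC[C@H]2C(C)(C)CCC[C@]12C | intermediate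
23 | (13S)-labd-7-ene-15,17-diyl diacetate | CC(=O)OCC[C@@H](C)CC[C@H]1C(COC(C)=O)=CC[C@H]2C(C)(C)CCC[C@]12C | target

**Step count**

Total: 11 steps. Longest linear sequence: 11 steps (1 → 23).

**Steps most likely to fail, with fallbacks**

Step 8. Insertions may be miscounted when the four cycles are run without purification (unreacted boronic ester carried into the next cycle, or a second insertion by surviving carbenoid). The 1,2-shift of the carbamate boronate may also be slow enough for the complex to revert, which lowers conversion and the C13 ratio. The fallback sets out from 13 and comes back at 20. Only the first CH2 insertion is run and 16 is isolated. The alkenyllithium made from (Z)-tert-butyl[(3-iodobut-2-en-1-yl)oxy]dimethylsilane (iodine cis to the CH2O group) and t-BuLi (Et2O, −78 °C) is added to 16, and the alkenyl boronate is treated with I2 and then NaOMe in MeOH (Zweifel olefination). The boron-to-carbon shift and anti elimination should place C12 trans to C15 and give (13E)-15-(tert-butyldimethylsilyloxy)labda-7,13-diene F1. Bu4NF in THF should then free (13E)-labda-7,13-dien-15-ol F2. Hydrogenation of this geraniol-type allylic alcohol with Ru(OAc)2[(R)-BINAP] under H2 in MeOH is hydroxyl-directed, should leave the isolated C7=C8 alkene, and should give the (S)-citronellol-type centre, that is 20.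

Step 7. The amine oxide may not discriminate fully between the cyclohexyl–boron bonds and the C11–boron bond, and the hindered conjugated methylene may take up the dialkylborane slowly. The fallback sets out from 9 and comes back at 13. Hydroboration with 9-BBN (THF, 60 °C) should give 9-(drim-7-en-11-yl)-9-borabicyclo[3.3.1]nonane F3 with the same α-face delivery of hydrogen to C9, and NaOH/H2O2 should oxidise it to (−)-drimenol F4, which can be checked against the natural product. I2, PPh3 and imidazole in toluene at 80 °C should give 11-iododrim-7-ene F5. Iodine–lithium exchange with t-BuLi (2.1 equiv, Et2O/pentane, −78 °C) and trapping with 2-isopropoxy-4,4,5,5-tetramethyl-1,3,2-dioxaborolane should give 13, the C–B bond now being made by borylation of an organolithium.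

Step 10. Site selectivity may erode (attack at the C9 methine or at C6), and the allylic alcohol may be oxidised further to the enal. The fallback sets out from 21 and comes back at 22. mCPBA (CH2Cl2, NaHCO3, 0 °C) should epoxidise C7=C8 from the α face to give 7α,8α-epoxylabdan-15-yl acetate F6. Cp2TiCl (from Cp2TiCl2 and Mn dust, THF, rt) should open the epoxide at the tertiary carbon C8 and, after hydrogen loss from C17, give 7α-hydroxylabd-8(17)-en-15-yl acetate F7. Catalytic Ph3SiOReO3 (Et2O, 0 °C) should then move the hydroxyl group from C7 to C17 by 1,3-transposition, towards the more stable endocyclic trisubstituted alkene, that is 22.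

**Further compounds**

F1 | step 8 | (13E)-15-(tert-butyldimethylsilyloxy)labda-7,13-diene | CC(C)(C)[Si](C)(C)OC/C=C(\C)CC[C@H]1C(C)=CC[C@H]2C(C)(C)CCC[C@]12C
F2 | step 8 | (13E)-labda-7,13-dien-15-ol | OC/C=C(\C)CC[C@H]1C(C)=CC[C@H]2C(C)(C)CCC[C@]12C
F3 | step 7 | 9-(drim-7-en-11-yl)-9-borabicyclo[3.3.1]nonane | C1CC2CCCC(C1)B2C[C@H]1C(C)=CC[C@H]2C(C)(C)CCC[C@]12C
F4 | step 7 | (−)-drimenol | OC[C@H]1C(C)=CC[C@H]2C(C)(C)CCC[C@]12C
F5 | step 7 | 11-iododrim-7-ene | IC[C@H]1C(C)=CC[C@H]2C(C)(C)CCC[C@]12C
F6 | step 10 | 7α,8α-epoxylabdan-15-yl acetate | CC(=O)OCC[C@@H](C)CC[C@H]1[C@]3(C)O[C@@H]3C[C@H]2C(C)(C)CCC[C@]12C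
F7 | step 10 | 7α-hydroxylabd-8(17)-en-15-yl acetate | CC(=O)OCC[C@@H](C)CC[C@H]1C(=C)[C@H](O)C[C@H]2C(C)(C)CCC[C@]12C
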